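**Retrosynthetic overview**
1. Last C–C bond: enantioselective 1,4-arylation of a fully substituted chromone with a silylated catechol boronic acid sets C2 (S) one step before the end.
2. C6 prenyl comes from a [1,3] O→C shift of a 7-O-prenyl ether; the C8 (R)-carbinol chain comes from Shi epoxidation and epoxide-to-allylic-alcohol isomerisation of a C8 prenyl group.
3. Key step: chelation-controlled Claisen–Cope rearrangement of 5,7-bis(prenyloxy)chromone. Ring A is dearomatised to cyclohexadienones and the two identical prenyl ethers become different (O5 prenyl moves to C8, O7 prenyl stays).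
4. Ring order: ring A is bought as phloroacetophenone; the pyranone ring is closed on its single free ortho-OH; ring B (from 4-bromocatechol) is attached last.

Assumption: the descriptors read from the SMILES are (2S) at the flavanone carbon and (R) at the side-chain carbinol; the silylated catechol boronic acid is prepared, not bought.

**Route**

Step 1
Reactants: 1 2,4,6-trihydroxyacetophenone; 2 prenyl bromide
Product: 3 1-[2-hydroxy-4,6-bis(3-methylbut-2-enyloxy)phenyl]ethanone
Conditions: 2 (2.2 equiv), K2CO3, acetone, reflux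
Reagents that add atoms: prenyl bromide 2, CC(C)=CCBr
Why: Williamson etherification alkylates the para and one ortho hydroxyl while the second ortho hydroxyl stays locked in its hydrogen bond to the acetyl carbonyl, leaving exactly one free ortho-OH for the pyranone closure.

Step 2
Reactants: 3 1-[2-hydroxy-4,6-bis(3-methylbut-2-enyloxy)phenyl]ethanone
Product: 5 5,7-bis(3-methylbut-2-enyloxy)-4H-chromen-4-one, via enaminone 4 (not isolated)
Conditions: DMF-DMA, toluene, 100 °C; then AcOH, 80 °C
Reagents that add atoms: N,N-dimethylformamide dimethyl acetal, COC(OC)N(C)C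
Why: Enaminone condensation at the methyl ketone followed by acid-mediated addition–elimination of the only free phenol (loss of dimethylamine) closes the pyranone ring without any regiochemical choice, and the prenyl ethers tolerate these conditions.

Step 3
Reactants: 5 5,7-bis(3-methylbut-2-enyloxy)-4H-chromen-4-one
Product: 8 5-hydroxy-8-(3-methylbut-2-enyl)-7-(3-methylbut-2-enyloxy)-4H-chromen-4-one, via ortho-dienone 6 (not isolated), via para-dienone 7 (not isolated)
Conditions: Eu(fod)3 [fod = 6,6,7,7,8,8,8-heptafluoro-2,2-dimethyloctane-3,5-dionate] (10 mol%), CHCl3, 65 °C, sealed tube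
Reagents that add atoms: none
Why: Lewis-acid-accelerated aromatic Claisen then Cope rearrangement, in which trivalent europium chelated between the C4 carbonyl and O5 activates only the 5-O-prenyl ether, the first [3,3] shift to C6 dearomatises ring A (6), the second [3,3] shift carries the allyl unit to C8 (7) and enolisation restores the arene, while the unchelated 7-O-prenyl ether does not rearrange at this temperature.

Step 4
Reactants: 8 5-hydroxy-8-(3-methylbut-2-enyl)-7-(3-methylbut-2-enyloxy)-4H-chromen-4-one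
Product: 9 8-{[(2R)-3,3-dimethyloxiran-2-yl]methyl}-5-hydroxy-7-(3-methylbut-2-enyloxy)-4H-chromen-4-one
Conditions: D-fructose-derived Shi ketone (30 mol%), Oxone (2KHSO5·KHSO4·K2SO4, 1.4 equiv KHSO5), K2CO3, Bu4NHSO4, MeCN/dimethoxymethane/aq. Na2B4O7 buffer (pH about 10), 0 °C
Reagents that add atoms: potassium peroxymonosulfate (active part of Oxone), [K+].[O-]S(=O)(=O)OO
Why: Shi asymmetric epoxidation, in which the chiral dioxirane attacks the electron-richer C-prenyl olefin markedly faster than the inductively deactivated olefin of the aryl prenyl ether (as in 6,7-selective epoxidation of geranyl acetate) and the spiro transition state of the D-fructose-derived ketone gives the (R)-epoxide, which fixes the future carbinol carbon.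

Step 5
Reactants: 9 8-{[(2R)-3,3-dimethyloxiran-2-yl]methyl}-5-hydroxy-7-(3-methylbut-2-enyloxy)-4H-chromen-4-one
Product: 10 5-hydroxy-8-[(2R)-2-hydroxy-3-methylbut-3-enyl]-7-(3-methylbut-2-enyloxy)-4H-chromen-4-one
Conditions: Et2Al(TMP) (4 equiv, from Et2AlCl + LiTMP), toluene, 0 °C; aq. potassium sodium tartrate
Reagents that add atoms: none
Why: Yamamoto epoxide-to-allylic-alcohol isomerisation, in which the hindered aluminium amide binds the epoxide oxygen and removes a methyl proton in a syn-elimination that cleaves only the tertiary C–O bond, so the secondary C–O bond keeps its (R) configuration and the isopropenyl carbinol forms (one equivalent is consumed by the 5-OH).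

Step 6
Reactants: 10 5-hydroxy-8-[(2R)-2-hydroxy-3-methylbut-3-enyl]-7-(3-methylbut-2-enyloxy)-4H-chromen-4-one
Product: 11 5,7-dihydroxy-8-[(2R)-2-hydroxy-3-methylbut-3-enyl]-6-(3-methylbut-2-enyl)-4H-chromen-4-one
Conditions: montmorillonite K10 (acid-activated aluminosilicate clay, idealised Al2Si4O10(OH)2·nH2O), CH2Cl2, 0 °C
Reagents that add atoms: none
Why: Acid-clay-promoted [1,3] prenyl shift (ion-pair dissociation and recombination of the aryl prenyl ether), in which the prenyl cation recombines through its unsubstituted terminus with C6, the only free nucleophilic carbon of ring A, and low temperature limits chroman formation and ionisation of the allylic alcohol.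

Step 7
Reactants: 11 5,7-dihydroxy-8-[(2R)-2-hydroxy-3-methylbut-3-enyl]-6-(3-methylbut-2-enyl)-4H-chromen-4-one
Product: 12 5,7-bis(tert-butyldimethylsilyloxy)-8-[(2R)-2-(tert-butyldimethylsilyloxy)-3-methylbut-3-enyl]-6-(3-methylbut-2-enyl)-4H-chromen-4-one
Conditions: TBSOTf (4 equiv), 2,6-lutidine, CH2Cl2, −40 to 0 °C
Reagents that add atoms: tert-butyldimethylsilyl triflate, CC(C)(C)[Si](C)(C)OS(=O)(=O)C(F)(F)F
Why: Silylation with the silyl triflate masks both phenols (including the chelated 5-OH) and the allylic alcohol, so that no phenoxide deactivates the enone and no rhodium-mediated allylic alcohol isomerisation can occur in the arylation.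

Step 8
Reactants: 13 4-bromobenzene-1,2-diol
Product: 14 4-bromo-1,2-bis(tert-butyldimethylsilyloxy)benzene
Conditions: TBSCl (2.4 equiv), imidazole, DMF, rt
Reagents that add atoms: tert-butyldimethylsilyl chloride, CC(C)(C)[Si](C)(C)Cl
Why: Imidazole-promoted silylation protects both catechol hydroxyls with a group that is removed by fluoride at the end.

Step 9
Reactants: 14 4-bromo-1,2-bis(tert-butyldimethylsilyloxy)benzene
Product: 16 [3,4-bis(tert-butyldimethylsilyloxy)phenyl]boronic acid, via aryllithium 15 (not isolated)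
Conditions: n-BuLi, THF, −78 °C; B(OiPr)3; then 1 M HCl, 0 °C
Reagents that add atoms: n-butyllithium, [Li]CCCC; triisopropyl borate, CC(C)OB(OC(C)C)OC(C)C; water, O
Why: Bromine–lithium exchange followed by borylation and brief cold acidic hydrolysis gives the boronic acid, and the aryl silyl ethers survive because the lithium is not ortho to a silyloxy group and the acid contact is short.

Step 10
Reactants: 12 5,7-bis(tert-butyldimethylsilyloxy)-8-[(2R)-2-(tert-butyldimethylsilyloxy)-3-methylbut-3-enyl]-6-(3-methylbut-2-enyl)-4H-chromen-4-one; 16 [3,4-bis(tert-butyldimethylsilyloxy)phenyl]boronic acid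
Product: 17 (2S)-2-[3,4-bis(tert-butyldimethylsilyloxy)phenyl]-5,7-bis(tert-butyldimethylsilyloxy)-8-[(2R)-2-(tert-butyldimethylsilyloxy)-3-methylbut-3-enyl]-6-(3-methylbut-2-enyl)chroman-4-one
Conditions: [RhCl(C2H4)2]2 (2.5 mol%), (1S,4S)-2,5-diphenylbicyclo[2.2.2]octa-2,5-diene (5.5 mol%), KOH (10 mol%), 16 (3 equiv), dioxane/H2O 10:1, 50–70 °C
Reagents that add atoms: none
Why: Hayashi–Miyaura asymmetric 1,4-addition to a chromone, in which the aryl–rhodium species (monovalent rhodium) inserts the C2=C3 bond from the Re face of C2 as dictated by the C2-symmetric diene (the sense that gives (S)-3-arylcyclohexanones by analogy, to be confirmed on the first run; both ligand enantiomers are available), water protonates the rhodium enolate to give the (2S)-flavanone, the borate-buffered medium avoids retro-oxa-Michael racemisation, and the isolated olefins are not attacked.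

Step 11
Reactants: 17 (2S)-2-[3,4-bis(tert-butyldimethylsilyloxy)phenyl]-5,7-bis(tert-butyldimethylsilyloxy)-8-[(2R)-2-(tert-butyldimethylsilyloxy)-3-methylbut-3-enyl]-6-(3-methylbut-2-enyl)chroman-4-one
Product: 18 (2S)-2-(3,4-dihydroxyphenyl)-5,7-dihydroxy-8-[(2R)-2-hydroxy-3-methylbut-3-enyl]-6-(3-methylbut-2-enyl)chroman-4-one
Conditions: Et3N·3HF, THF, rt to 40 °C
Reagents that add atoms: none
Why: Fluoride-driven desilylation (Si–F bond formation) under slightly acidic, non-basic conditions removes all five silyl groups without enolising C3, so the (2S) centre, the prenyl group and the allylic alcohol are preserved.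

**Compound list**
1 | 2,4,6-trihydroxyacetophenone | CC(=O)c1c(O)cc(O)cc1O | starting material
2 | prenyl bromide (1-bromo-3-methylbut-2-ene) | CC(C)=CCBr | starting material
3 | 1-[2-hydroxy-4,6-bis(3-methylbut-2-enyloxy)phenyl]ethanone | CC(=O)c1c(O)cc(OCC=C(C)C)cc1OCC=C(C)C | intermediate
4 | (E)-3-(dimethylamino)-1-[2-hydroxy-4,6-bis(3-methylbut-2-enyloxy)phenyl]prop-2-en-1-one (enaminone, not isolated) | CN(C)/C=C/C(=O)c1c(O)cc(OCC=C(C)C)cc1OCC=C(C)C | intermediate
5 | 5,7-bis(3-methylbut-2-enyloxy)-4H-chromen-4-one | CC(C)=CCOc1cc(OCC=C(C)C)c2c(c1)OC=CC2=O | intermediate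
6 | 6-(2-methylbut-3-en-2-yl)-7-(3-methylbut-2-enyloxy)-6H-chromene-4,5-dione (ortho-dienone, racemic at C6, not isolated) | O=C1C=COC2=C1C(=O)C(C(C)(C)C=C)C(OCC=C(C)C)=C2 | intermediate
7 | 8-(3-methylbut-2-enyl)-7-(3-methylbut-2-enyloxy)-8H-chromene-4,5-dione (para-dienone, racemic at C8, not isolated) | O=C1C=COC2=C1C(=O)C=C(OCC=C(C)C)C2CC=C(C)C | intermediate
8 | 5-hydroxy-8-(3-methylbut-2-enyl)-7-(3-methylbut-2-enyloxy)-4H-chromen-4-one | CC(C)=CCOc1cc(O)c2c(c1CC=C(C)C)OC=CC2=O | intermediate
9 | 8-{[(2R)-3,3-dimethyloxiran-2-yl]methyl}-5-hydroxy-7-(3-methylbut-2-enyloxy)-4H-chromen-4-one | CC(C)=CCOc1cc(O)c2c(c1C[C@H]3OC3(C)C)OC=CC2=O | intermediate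
10 | 5-hydroxy-8-[(2R)-2-hydroxy-3-methylbut-3-enyl]-7-(3-methylbut-2-enyloxy)-4H-chromen-4-one | C=C(C)[C@H](O)Cc1c(OCC=C(C)C)cc(O)c2c1OC=CC2=O | intermediate
11 | 5,7-dihydroxy-8-[(2R)-2-hydroxy-3-methylbut-3-enyl]-6-(3-methylbut-2-enyl)-4H-chromen-4-one | C=C(C)[C@H](O)Cc1c(O)c(CC=C(C)C)c(O)c2c1OC=CC2=O | intermediate
12 | 5,7-bis(tert-butyldimethylsilyloxy)-8-[(2R)-2-(tert-butyldimethylsilyloxy)-3-methylbut-3-enyl]-6-(3-methylbut-2-enyl)-4H-chromen-4-one | C=C(C)[C@H](O[Si](C)(C)C(C)(C)C)Cc1c(O[Si](C)(C)C(C)(C)C)c(CC=C(C)C)c(O[Si](C)(C)C(C)(C)C)c2c1OC=CC2=O | intermediate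
13 | 4-bromobenzene-1,2-diol (4-bromocatechol) | Oc1ccc(Br)cc1O | starting material
14 | 4-bromo-1,2-bis(tert-butyldimethylsilyloxy)benzene | CC(C)(C)[Si](C)(C)Oc1ccc(Br)cc1O[Si](C)(C)C(C)(C)C | intermediate
15 | [3,4-bis(tert-butyldimethylsilyloxy)phenyl]lithium (not isolated) | [Li]c1ccc(O[Si](C)(C)C(C)(C)C)c(O[Si](C)(C)C(C)(C)C)c1 | intermediate
16 | [3,4-bis(tert-butyldimethylsilyloxy)phenyl]boronic acid | OB(O)c1ccc(O[Si](C)(C)C(C)(C)C)c(O[Si](C)(C)C(C)(C)C)c1 | intermediate
17 | (2S)-2-[3,4-bis(tert-butyldimethylsilyloxy)phenyl]-5,7-bis(tert-butyldimethylsilyloxy)-8-[(2R)-2-(tert-butyldimethylsilyloxy)-3-methylbut-3-enyl]-6-(3-methylbut-2-enyl)chroman-4-one | C=C(C)[C@H](O[Si](C)(C)C(C)(C)C)Cc1c(O[Si](C)(C)C(C)(C)C)c(CC=C(C)C)c(O[Si](C)(C)C(C)(C)C)c2c1O[C@H](c1ccc(O[Si](C)(C)C(C)(C)C)c(O[Si](C)(C)C(C)(C)C)c1)CC2=O | intermediate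
18 | (2S)-2-(3,4-dihydroxyphenyl)-5,7-dihydroxy-8-[(2R)-2-hydroxy-3-methylbut-3-enyl]-6-(3-methylbut-2-enyl)chroman-4-one (CNP0322081.2) | C=C(C)[C@H](O)Cc1c(O)c(CC=C(C)C)c(O)c2c1O[C@H](c1ccc(O)c(O)c1)CC2=O | target

**Step count**
Total: 11 steps. Longest linear sequence: 9 steps (steps 1–7, 10, 11); steps 8–9 are the side branch to the boronic acid.

**Three steps most likely to fail**

Step 3. The ortho-dienone 6 may enolise to the 6-(1,1-dimethylallyl) phenol instead of undergoing the Cope shift, or the second prenyl ether may interfere. The fallback differentiates the two oxygens with protecting groups instead of relying on chelation, and uses a 7-O-acetate, the pattern for which the tandem rearrangement is best established. It sets out from 1 and comes back at 8. Annulation of 1 with HC(OEt)3/HClO4 and then hot water gives 5,7-dihydroxy-4H-chromen-4-one F1. Acetylation of the non-chelated hydroxyl (Ac2O, pyridine, 0 °C) gives 7-acetoxy-5-hydroxy-4H-chromen-4-one F2. Mitsunobu etherification with prenol (PPh3, DIAD) gives 7-acetoxy-5-(3-methylbut-2-enyloxy)-4H-chromen-4-one F3. Eu(fod)3 in CHCl3 at 60 °C gives 7-acetoxy-5-hydroxy-8-(3-methylbut-2-enyl)-4H-chromen-4-one F4. Methanolysis with K2CO3/MeOH gives 5,7-dihydroxy-8-(3-methylbut-2-enyl)-4H-chromen-4-one F5. Alkylation with 2 and K2CO3 in acetone touches only the free 7-OH and returns 8.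

Step 6. The acid clay may cyclise the new C6 prenyl group or the C8 chain onto the neighbouring phenols, or simply cleave the prenyl ether. The fallback replaces the acid-mediated shift by neutral dealkylation followed by base-mediated C-alkylation. It sets out from 10 and comes back at 11. Pd(PPh3)4 with morpholine in THF at 50 °C (zerovalent palladium ionises the allylic C–O bond and the amine traps the prenyl unit) gives 5,7-dihydroxy-8-[(2R)-2-hydroxy-3-methylbut-3-enyl]-4H-chromen-4-one F6. C-prenylation of F6 with 2 and DBU in THF at 0 °C can occur only at C6 and gives 11. The O-alkylated by-product is 10 itself and is recycled.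

Step 10. The hexasubstituted, electron-rich chromone 12 may be too slow, or the hindered silyl ethers may hydrolyse before arylation. The fallback sets C2 earlier, on the less hindered 7-O-prenyl chromone, and moves the prenyl shift after the arylation. It sets out from 10 and comes back at 18. Silylation of 10 (TBSOTf, 2,6-lutidine) gives 5-(tert-butyldimethylsilyloxy)-8-[(2R)-2-(tert-butyldimethylsilyloxy)-3-methylbut-3-enyl]-7-(3-methylbut-2-enyloxy)-4H-chromen-4-one F7. Arylation of F7 with 16 under the conditions of step 10 gives the (2S)-flavanone 7-O-prenyl ether F8. The clay-promoted [1,3] shift of step 6 then gives the (2S)-7-hydroxy-6-prenyl flavanone tetrasilyl ether F9. Desilylation as in step 11 gives 18.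

**Further compounds**
F1 | step 3 | 5,7-dihydroxy-4H-chromen-4-one | O=C1C=COc2cc(O)cc(O)c12
F2 | step 3 | 7-acetoxy-5-hydroxy-4H-chromen-4-one | CC(=O)Oc1cc(O)c2c(c1)OC=CC2=O
F3 | step 3 | 7-acetoxy-5-(3-methylbut-2-enyloxy)-4H-chromen-4-one | CC(=O)Oc1cc(OCC=C(C)C)c2c(c1)OC=CC2=O
F4 | step 3 | 7-acetoxy-5-hydroxy-8-(3-methylbut-2-enyl)-4H-chromen-4-one | CC(=O)Oc1cc(O)c2c(c1CC=C(C)C)OC=CC2=O
F5 | step 3 | 5,7-dihydroxy-8-(3-methylbut-2-enyl)-4H-chromen-4-one | CC(C)=CCc1c(O)cc(O)c2c1OC=CC2=O
F6 | step 6 | 5,7-dihydroxy-8-[(2R)-2-hydroxy-3-methylbut-3-enyl]-4H-chromen-4-one | C=C(C)[C@H](O)Cc1c(O)cc(O)c2c1OC=CC2=O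
F7 | step 10 | 5-(tert-butyldimethylsilyloxy)-8-[(2R)-2-(tert-butyldimethylsilyloxy)-3-methylbut-3-enyl]-7-(3-methylbut-2-enyloxy)-4H-chromen-4-one | C=C(C)[C@H](O[Si](C)(C)C(C)(C)C)Cc1c(OCC=C(C)C)cc(O[Si](C)(C)C(C)(C)C)c2c1OC=CC2=O
F8 | step 10 | (2S)-2-[3,4-bis(tert-butyldimethylsilyloxy)phenyl]-5-(tert-butyldimethylsilyloxy)-8-[(2R)-2-(tert-butyldimethylsilyloxy)-3-methylbut-3-enyl]-7-(3-methylbut-2-enyloxy)chroman-4-one | C=C(C)[C@H](O[Si](C)(C)C(C)(C)C)Cc1c(OCC=C(C)C)cc(O[Si](C)(C)C(C)(C)C)c2c1O[C@H](c1ccc(O[Si](C)(C)C(C)(C)C)c(O[Si](C)(C)C(C)(C)C)c1)CC2=O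
F9 | step 10 | (2S)-2-[3,4-bis(tert-butyldimethylsilyloxy)phenyl]-5-(tert-butyldimethylsilyloxy)-8-[(2R)-2-(tert-butyldimethylsilyloxy)-3-methylbut-3-enyl]-7-hydroxy-6-(3-methylbut-2-enyl)chroman-4-one | C=C(C)[C@H](O[Si](C)(C)C(C)(C)C)Cc1c(O)c(CC=C(C)C)c(O[Si](C)(C)C(C)(C)C)c2c1O[C@H](c1ccc(O[Si](C)(C)C(C)(C)C)c(O[Si](C)(C)C(C)(C)C)c1)CC2=O
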